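The small charge of Sunday's run, 0.050 M, read a mean of 60.5% product, and Friday's larger charge, 0.075 M, 50.7%.

| flask | substrate | coupling partner | free catalyst | remark | time |
|---|---|---|---|---|---|
| Sunday's | 0.050 M (in portions, 3) | 0.20 M | 0.11 mM | run made earlier; portions every 20 s |  |
| Friday's | 0.075 M (in portions, 3) | 0.20 M | 0.11 mM | run made earlier; portions every 20 s |  |
| flask | 0.10 M (in portions, 3) | 0.200 M | 0.11 mM | the portions of substrate follow each other after 20 s, the first at the start | 20 h |

- Sunday's (time / h: product / %, substrate / %): 1.50: 59.0, 0; 2.50: 60.3, 0; 4.00: 62.0, 0.5; 8.00: 60.5, 0.2; 12.0: 59.4, 0; 20.0: 61.6, 0
- Friday's (time / h: product / %, substrate / %): 3.00: 50.6, 0.6; 6.00: 51.1, 0; 10.0: 51.6, 0.4; 12.0: 50.4, 0; 15.0: 51.1, 0.4; 20.0: 49.5, 0.8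

(each reading ± 1 percentage point)

* which holds at 20 h: what has brought the reaction to rest, or that it has not come to rest (it is still moving / all of the substrate has reacted / no working catalyst is left / forward and back rates have come level / the coupling partner has run out first)
* amount of product at 20 h, in percent of the substrate charged

- the numbers in the tables scatter with a standard deviation of 1 percentage point
- a reading or a percentage of product counts all its forms, free or not
- the reaction counts as stopped when no species that holds the substrate changes by six tenths of a point or more over the second half of the time

In both runs substrate stayed within scatter of zero and product stayed flat, so I expected this flask to stop with its substrate, the limiting reagent, reacted. I reckoned with the marginal yield, the fraction of added charge that ends as product. Friday's extra charge over Sunday's puts it at 31.2%, below Sunday's average.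

If the added charge made no product, Friday's product spread over this flask's charge would give a floor of 38.0%. If substrate is lost at second order against first-order coupling, the reciprocal of the yield bends downward with charge, so its straight line through both runs raises the floor to 43.7%. If the marginal yield keeps falling, the last step earns less than 31.2%, which gives a ceiling of 45.8%. Both limits are readings and carry their scatter. I committed to the middle, 44.8%.

The forecast said all of the substrate has reacted and 45%, inside my bracket, reading “a side reaction of higher order in substrate”.

The flask ended: all of the substrate has reacted, with 44.2% product, also inside.

    coupling partner + free catalyst ⇌ catalyst intermediate A (K = 8.20 M⁻¹, k = 1870 M⁻¹ min⁻¹)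
    substrate + catalyst intermediate A → catalyst intermediate B (k = 774 M⁻¹ min⁻¹)
    catalyst intermediate B ⇌ catalyst intermediate C (K = 0.560, k = 309 min⁻¹)
    catalyst intermediate C → free catalyst + product (k = 13400 min⁻¹)
    crystals ⇌ product, rate k5*(cs5 - [product]) while solid is left; crystals form when [product] > cs5 (solubility = 6.80 mM, k = 8.36 min⁻¹)
    2 substrate → homo dimer (k = 0.756 M⁻¹ min⁻¹)

This flask was at rest: substrate stood at 0% after 10.0 h, the largest change over the second half was 0 percentage points, and after 200 h product still read 44.2%. The marginal yield could therefore be taken from finished flasks. The step from Friday's readings to this flask gave 24.8%, below the 31.2% I carried. The neighbour charged with 0.40 M ended at 17.7% with substrate at 0%, and its step beyond this flask gave 8.81%.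

(The runs are simulated with constants of no real substance; noise was put on by code.)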